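I started from a small charge, a fraction 0.667 of it starting material and the rest other conformer, and asked how many times its clock goes round in 5.0 min.

| flask | starting material | other conformer | protic impurity | temperature | remark | time |
|---|---|---|---|---|---|---|
| alder | 0.25 M | 0.090 M | 0.090 M | 20 °C | run made earlier |  |
| ash | 0.40 M | 0.090 M | 0.090 M | 42 °C | run made earlier |  |
| Sunday's | 0.18 M | 0.0900 M | 0.0900 M | 30 °C |  | 5.0 min |
| Saturday's | 0.18 M | 0.0900 M | 0.0900 M | 50 °C |  | 5.0 min |
| Monday's | 0.18 M | 0.0900 M | 0.0900 M | 10 °C |  | 5.0 min |

- alder (time / min: target / %, starting material / %): 0.417: 0, 74.7; 1.33: 4.8, 74.6; 2.00: 5.3, 72.7; 3.00: 10.0, 67.9; 5.00: 14.7, 61.0; 6.00: 18.3, 57.5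
- ash (time / s: target / %, starting material / %): 20.0: 10.3, 70.5; 40.0: 17.7, 58.9; 60.0: 21.0, 49.4; 80.0: 23.7, 41.9; 90.0: 27.4, 37.7; 120: 29.0, 28.8

(readings scatter by 1 percentage point)

1. which flask leads in amount of target, in percent of the starting material and other conformer together charged ("all alike" within 1.5 percentage points) (Sunday's / Saturday's / Monday's / all alike)
2. how much target is there at the end, in percent of the starting material and other conformer together charged: Sunday's
3. how much target is there at the end, in percent of the starting material and other conformer together charged: Saturday's
4. how much target is there at the end, in percent of the starting material and other conformer together charged: Monday's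

- steps that have been proposed: target <-> isomer of the product A; starting material + protic impurity -> quenched substrate; starting material -> target; target -> over-reaction product; target <-> isomer of the product B; starting material <-> other conformer; other conformer -> isomer of the product A
- in a conversion other conformer counts as not yet reacted

In the readings the logarithm of starting material fell at 0.0558 /min in the alder run and at 0.537 /min in the ash run. I laid the logarithm of this constant on a straight line in temperature through those two runs. The turnovers, that constant times the time, then came to 6.12 for Saturday's, 0.781 for Sunday's and 0.0995 for Monday's.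

Monday's, the cold extreme, has few turnovers, so I reckoned its target as a selectivity times the starting fraction times the turnovers. The readings of the alder run gained 0.789 of target per unit of starting material lost, which gave 5.24% for Monday's.

Saturday's, the hot extreme, has many turnovers, at 0.817 min for each, and with the reacted fraction in place of the turnovers and none of its target used up, that reckoning gives 52.5%. But the same ratio read in the ash run was 0.448, so I took target in the ash run, which differs from the alder run in its charge as well as its temperature, to be used up as well as made. At 2.50 min I reckoned Saturday's feed at 4.69% of the charge, and from there on I expected its target to be used up more than made. Sunday's lies between, with 28.5% by the same reckoning, and I expected it to stand somewhat below that and to lead, though that was a judgement, for I put no number on the loss in Saturday's.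

The forecast named Sunday's, with 25%, 14% and 4.8% for Sunday's, Saturday's and Monday's, and said that Saturday's “peaks early, then drains”. The flasks gave 23.7%, 14.3% and 5.22% in that order, so Sunday's led.

    target ⇌ isomer of the product A (K = 1.10, k = 0.0160 /s, Ea = 81.0 kJ/mol, ΔH = −39.0 kJ/mol)
    starting material + protic impurity → quenched substrate (k = 0.0900 /M/s, Ea = 53.0 kJ/mol)
    starting material → target (k = 0.0150 /s, Ea = 78.0 kJ/mol)
    target → over-reaction product (k = 0.00660 /s, Ea = 94.0 kJ/mol)
    target ⇌ isomer of the product B (K = 2.60, k = 7.20 × 10⁻⁴ /s, Ea = 89.0 kJ/mol, ΔH = −21.0 kJ/mol)
    starting material ⇌ other conformer (K = 0.130, k = 0.0130 /s, Ea = 78.0 kJ/mol, ΔH = 20.0 kJ/mol)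
    other conformer → isomer of the product A (k = 0.0240 /s, Ea = 96.0 kJ/mol)
    (constants at 50 °C)

Saturday's turnovers reckoned 0.220% of the charge unreacted at the end, and 0.309% stood. In Saturday's, each step taken net, target was made 1.81 times faster than used at 0.610 min, yet at 5.00 min over-reaction product stood at 40.4% against 14.3% of target. Reading Saturday's at 2.0 min cuts the turnovers to 2.45, which reckons 8.63% unreacted and, with none used up, 48.1% of target. Saturday's at that time held 8.97% unreacted and 24.8% of target.

All runs come from a simulation with made-up constants.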